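**Strategy.** Everything rests on cutting the dihydrobenzofuran at C2–C3 and O1–C2: C3 (the diaryl methine on the resorcinol ring) and C2 (the O-benzylic carbon bearing the 4-oxygenated phenyl) are trans neighbours bridged by phenolic O1, so an o-quinone methide and a benzylic sulfonium ylide give the ring, both stereocentres and the trans relationship in one [4+1] annulation. The precursor is a racemic o-hydroxybenzyl sulfone on a 4-bromo-resorcinol core, paired with a C2-symmetric thiolanium salt; all phenols travel as MOM ethers from the start, so no late ether exchange is needed. The bromide then becomes a boronic acid for asymmetric arylation of a pyranochromone, and light opens the chromene last.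

Key step: step 10

Assumption: the sense of induction of the (2R,5R)-thiolanium ylide (step 10) and of the rhodium/(S,S)-diene catalyst (step 15) is taken to match that known for benzylic-ylide epoxide formation and for aryl addition to cyclic enones; were either opposite, the mirror-image sulfide (from (2R,5R)-hexane-2,5-diol) or ligand would be used with no other change.

**Route**

Step 1
Reactants: 1 5-bromo-2,4-dihydroxybenzaldehyde
Product: 2 5-bromo-2-hydroxy-4-(methoxymethoxy)benzaldehyde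
Conditions: MOMCl (1.05 equiv), K2CO3 (1.1 equiv), acetone, 0 °C → rt
Reagents that add atoms: chloromethyl methyl ether, COCCl
Why: Williamson etherification should go to the 4-OH, because the 2-OH is held in a hydrogen bond to the formyl group and is the less acidic and less nucleophilic phenol.

Step 2
Reactants: 3 5-bromobenzene-1,3-diol
Product: 4 1-bromo-3,5-bis(methoxymethoxy)benzene
Conditions: NaH (2.4 equiv), MOMCl (2.4 equiv), DMF, 0 °C → rt
Reagents that add atoms: chloromethyl methyl ether, COCCl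
Why: Exhaustive Williamson etherification of the two equivalent phenoxides.

Step 3
Reactants: 4 1-bromo-3,5-bis(methoxymethoxy)benzene; 2 5-bromo-2-hydroxy-4-(methoxymethoxy)benzaldehyde
Product: 6 4-bromo-2-{[3,5-bis(methoxymethoxy)phenyl](hydroxy)methyl}-5-(methoxymethoxy)phenol (racemic), via Grignard reagent 5 (not isolated)
Conditions: 4 (2.3 equiv), Mg, I2 (cat.), THF, 45 °C; then 2, 0 °C → rt; aq NH4Cl
Reagents that add atoms: none
Why: Grignard addition to the aldehyde after the first equivalent has deprotonated the phenol (aryl Grignard reagents do not exchange with the aryl bromide of 2); the carbinol centre forms racemic, which is immaterial because it becomes sp2 in step 10.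

Step 4
Reactants: 6 o-hydroxybenzhydrol (racemic); 7 sodium p-toluenesulfinate
Product: 8 4-bromo-2-{[3,5-bis(methoxymethoxy)phenyl](4-methylbenzenesulfonyl)methyl}-5-(methoxymethoxy)phenol (racemic)
Conditions: 7 (3 equiv), AcOH–CH2Cl2 (1:3), rt
Reagents that add atoms: none
Why: Acid-promoted SN1 substitution of the benzylic hydroxyl by sulfinate sulfur; the ortho-OH and para-OMOM make ionisation easy enough for acetic acid, well below the acidity that cleaves aryl MOM acetals, and the sulfone is the thermodynamic product.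

Step 5
Reactants: 9 (2S,5S)-hexane-2,5-diol
Product: 10 (2S,5S)-hexane-2,5-diyl dimethanesulfonate
Conditions: MsCl (2.4 equiv), Et3N (3 equiv), CH2Cl2, 0 °C
Reagents that add atoms: methanesulfonyl chloride, CS(=O)(=O)Cl
Why: O-sulfonylation leaves both C–O bonds intact, so both stereocentres are retained.

Step 6
Reactants: 10 (2S,5S)-hexane-2,5-diyl dimethanesulfonate
Product: 11 (2R,5R)-2,5-dimethylthiolane
Conditions: Na2S·9H2O (1.3 equiv), DMSO, rt; distillation
Reagents that add atoms: sodium sulfide, [Na+].[Na+].[S-2]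
Why: Double SN2 displacement by sulfide (the second one a 5-exo-tet ring closure) inverts both centres, turning the (2S,5S) dimesylate into the (2R,5R) thiolane.

Step 7
Reactants: 12 4-(methoxymethoxy)benzaldehyde
Product: 13 [4-(methoxymethoxy)phenyl]methanol
Conditions: NaBH4 (0.6 equiv), MeOH, 0 °C
Reagents that add atoms: none
Why: Borohydride reduction of an aryl aldehyde, to which the MOM ether is inert.

Step 8
Reactants: 13 [4-(methoxymethoxy)phenyl]methanol
Product: 14 1-(bromomethyl)-4-(methoxymethoxy)benzene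
Conditions: CBr4 (1.2 equiv), PPh3 (1.2 equiv), CH2Cl2, 0 °C; used at once
Reagents that add atoms: tetrabromomethane, BrC(Br)(Br)Br
Why: Appel bromination is neutral, so the acid-labile MOM ether should survive.

Step 9
Reactants: 14 1-(bromomethyl)-4-(methoxymethoxy)benzene; 11 (2R,5R)-2,5-dimethylthiolane
Product: 15 (2R,5R)-1-[4-(methoxymethoxy)benzyl]-2,5-dimethylthiolan-1-ium tetrafluoroborate
Conditions: 14 (1.1 equiv), AgBF4 (1.0 equiv), CH2Cl2, 0 °C → rt, dark
Reagents that add atoms: silver tetrafluoroborate, [Ag+].F[B-](F)(F)F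
Why: S-alkylation of the sulfide driven by precipitation of AgBr; the thiolane is C2-symmetric, so sulfur is not a stereocentre and a single salt forms.

Step 10
Reactants: 8 o-hydroxybenzyl sulfone (racemic); 15 chiral thiolanium tetrafluoroborate
Product: 19 (2R,3R)-5-bromo-3-[3,5-bis(methoxymethoxy)phenyl]-6-(methoxymethoxy)-2-[4-(methoxymethoxy)phenyl]-2,3-dihydro-1-benzofuran, via o-quinone methide 16 (not isolated), via sulfonium ylide 17 (not isolated), via anti betaine 18 (not isolated)
Conditions: 15 (1.3 equiv), Cs2CO3 (3 equiv), 4 Å MS, MeCN, −20 °C → rt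
Reagents that add atoms: none
Why: Cs2CO3 deprotonates the phenol of 8, which expels p-toluenesulfinate to give o-quinone methide 16, and also deprotonates the sulfonium α-CH2 of 15 to give the semi-stabilised ylide 17; the ylide carbon adds to the methide carbon (1,4-addition, forming C2–C3) to give betaine 18, whose phenoxide then displaces the thiolane at C2 (forming O1–C2). The closest known reaction type is the [4+1] annulation of in situ o-quinone methides with sulfonium ylides, a Corey–Chaykovsky-type sequence that ends in a five-membered ether ring. The dihydrofuran ring closes by a 5-exo-tet SN2 displacement with inversion at C2. C2 is controlled by the C2-symmetric (2R,5R)-thiolane: the ylide aryl group lies away from the flanking methyl group and that methyl group shields one face of the ylide carbon, the sense this sulfide shows in benzylic-ylide epoxide formation, so attack followed by inversion should give (2R). C3 is controlled relative to C2, because betaine formation is reversible for a semi-stabilised ylide and only the anti betaine easily reaches the anti-periplanar O–C2–S geometry, which places the two aryl groups trans and makes C3 (R). The step thus needs trans diastereoselectivity and one absolute sense, secured by the two bulky aryl groups on C2 and C3 and by the chiral sulfide, and it needs chemoselectivity, secured because the aryl bromide and MOM ethers are inert to carbonate and the only acidic sites are the phenol and the sulfonium α-CH2.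

Step 11
Reactants: 19 (2R,3R)-5-bromo-2,3-diaryl-2,3-dihydrobenzofuran (tetra-MOM)
Product: 22 [(2R,3R)-3-[3,5-bis(methoxymethoxy)phenyl]-6-(methoxymethoxy)-2-[4-(methoxymethoxy)phenyl]-2,3-dihydro-1-benzofuran-5-yl]boronic acid, via aryllithium 20 (not isolated), via lithium aryl(triisopropoxy)borate 21 (not isolated)
Conditions: B(OiPr)3 (2 equiv), then n-BuLi (1.1 equiv), THF, −78 → −20 °C; aq NH4Cl
Reagents that add atoms: triisopropyl borate, CC(C)OB(OC(C)C)OC(C)C; water, O
Why: Bromine–lithium exchange with in situ borate trapping should outrun deprotonation at the benzylic C2–H and C3–H, the ortho-OMOM stabilises the aryllithium, and neither stereocentre is touched.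

Step 12
Reactants: 23 5,7-dihydroxy-4H-chromen-4-one; 24 3-chloro-3-methylbut-1-yne
Product: 25 5-hydroxy-7-[(2-methylbut-3-yn-2-yl)oxy]-4H-chromen-4-one
Conditions: 24 (1.5 equiv), K2CO3 (1.5 equiv), KI (cat.), CuI (5 mol %), acetone, 56 °C
Reagents that add atoms: none
Why: Copper-assisted O-alkylation by the tertiary propargylic chloride should occur only at 7-OH, since 5-OH is chelated to the C4 carbonyl and far less nucleophilic.

Step 13
Reactants: 25 5-hydroxy-7-propargyloxy chromone
Product: 26 5-(methoxymethoxy)-7-[(2-methylbut-3-yn-2-yl)oxy]-4H-chromen-4-one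
Conditions: NaH (1.1 equiv), MOMCl (1.3 equiv), DMF, 0 °C
Reagents that add atoms: chloromethyl methyl ether, COCCl
Why: Williamson etherification of the sodium phenoxide, which is far more acidic than the terminal alkyne; it also removes the 5-OH/C4=O chelate before the rearrangement.

Step 14
Reactants: 26 5-(methoxymethoxy)-7-propargyloxy chromone
Product: 28 5-(methoxymethoxy)-8,8-dimethyl-4H,8H-pyrano[2,3-h]chromen-4-one, via allenylphenol 27 (not isolated)
Conditions: PhNEt2, 190 °C
Reagents that add atoms: none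
Why: Aromatic propargyl Claisen rearrangement, expected at C8 (between O7 and ring oxygen O1, as for 7-propargyloxy chromones and coumarins lacking a chelated 5-OH), followed by 1,5-hydrogen shift and 6π-oxa-electrocyclisation to the angular chromene; any linear isomer would be removed by chromatography.

Step 15
Reactants: 22 dihydrobenzofuranylboronic acid; 28 5-(methoxymethoxy)pyranochromone
Product: 29 (2S)-2-{(2R,3R)-3-[3,5-bis(methoxymethoxy)phenyl]-6-(methoxymethoxy)-2-[4-(methoxymethoxy)phenyl]-2,3-dihydro-1-benzofuran-5-yl}-5-(methoxymethoxy)-8,8-dimethyl-2,3-dihydro-4H,8H-pyrano[2,3-h]chromen-4-one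
Conditions: 28 (1.5 equiv), [RhCl(C2H4)2]2 (2.5 mol %), (S,S)-Ph-bod* [(1S,4S)-2,5-diphenylbicyclo[2.2.2]octa-2,5-diene] (5.5 mol %), aq KOH (0.2 equiv), 1,4-dioxane–H2O (10:1), 40 °C
Reagents that add atoms: none
Why: Hayashi–Miyaura-type rhodium-catalysed asymmetric 1,4-addition (transmetalation, enantioface-selective insertion of the chromone C2=C3 bond, protonation of the rhodium enolate); the chiral diene sets flavanone C2 as (S), and the existing stereocentres sit four bonds from boron, so catalyst control should prevail.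

Step 16
Reactants: 29 penta-MOM pyranoflavanone
Product: 30 (2S)-2-[(2R,3R)-3-(3,5-dihydroxyphenyl)-6-hydroxy-2-(4-hydroxyphenyl)-2,3-dihydro-1-benzofuran-5-yl]-5-hydroxy-8,8-dimethyl-2,3-dihydro-4H,8H-pyrano[2,3-h]chromen-4-one
Conditions: aq HCl (3 M), MeOH–THF, 40 °C
Reagents that add atoms: none
Why: Acid-catalysed acetal methanolysis removes all five MOM groups under dilute protic conditions that 2,2-dimethylchromenes, flavanones and trans-2,3-diaryl-dihydrobenzofurans tolerate, with methanol trapping the formaldehyde equivalents.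

Step 17
Reactants: 30 pentahydroxy pyranoflavanone
Product: 32 (2S)-2-[(2R,3R)-3-(3,5-dihydroxyphenyl)-6-hydroxy-2-(4-hydroxyphenyl)-2,3-dihydro-1-benzofuran-5-yl]-5,7-dihydroxy-8-[(1Z)-3-methylbuta-1,3-dien-1-yl]-2,3-dihydro-4H-chromen-4-one, via o-quinone methide 31 (not isolated)
Conditions: hν (medium-pressure Hg lamp, Pyrex, λ > 300 nm), degassed MeCN (1 mM), 5 °C, stopped at partial conversion; 30 recycled; neutral work-up
Reagents that add atoms: none
Why: Photochemical electrocyclic ring opening of the 2,2-dimethyl-2H-chromene gives o-quinone methide 31, which undergoes a thermal [1,7]-hydrogen shift from a methyl group to O7 through a cyclic transition state that can only deliver the (1Z)-diene and the 7-OH, while the three stereocentres are not involved.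

**Compound list**

1 | 5-bromo-2,4-dihydroxybenzaldehyde | O=Cc1cc(Br)c(O)cc1O | starting material
2 | 5-bromo-2-hydroxy-4-(methoxymethoxy)benzaldehyde | O=Cc1cc(Br)c(OCOC)cc1O | intermediate
3 | 5-bromobenzene-1,3-diol | Oc1cc(O)cc(Br)c1 | starting material
4 | 1-bromo-3,5-bis(methoxymethoxy)benzene | COCOc1cc(Br)cc(OCOC)c1 | intermediate
5 | [3,5-bis(methoxymethoxy)phenyl]magnesium bromide | COCOc1cc([Mg]Br)cc(OCOC)c1 | intermediate
6 | 4-bromo-2-{[3,5-bis(methoxymethoxy)phenyl](hydroxy)methyl}-5-(methoxymethoxy)phenol (racemic) | OC(c1cc(Br)c(OCOC)cc1O)c1cc(OCOC)cc(OCOC)c1 | intermediate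
7 | sodium p-toluenesulfinate | Cc1ccc(S(=O)[O-])cc1.[Na+] | starting material
8 | 4-bromo-2-{[3,5-bis(methoxymethoxy)phenyl](4-methylbenzenesulfonyl)methyl}-5-(methoxymethoxy)phenol (racemic) | Cc1ccc(cc1)S(=O)(=O)C(c1cc(Br)c(OCOC)cc1O)c1cc(OCOC)cc(OCOC)c1 | intermediate
9 | (2S,5S)-hexane-2,5-diol | C[C@H](O)CC[C@H](C)O | starting material
10 | (2S,5S)-hexane-2,5-diyl dimethanesulfonate | C[C@H](OS(C)(=O)=O)CC[C@H](C)OS(C)(=O)=O | intermediate
11 | (2R,5R)-2,5-dimethylthiolane | C[C@@H]1CC[C@@H](C)S1 | intermediate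
12 | 4-(methoxymethoxy)benzaldehyde | COCOc1ccc(C=O)cc1 | starting material
13 | [4-(methoxymethoxy)phenyl]methanol | COCOc1ccc(CO)cc1 | intermediate
14 | 1-(bromomethyl)-4-(methoxymethoxy)benzene | COCOc1ccc(CBr)cc1 | intermediate
15 | (2R,5R)-1-[4-(methoxymethoxy)benzyl]-2,5-dimethylthiolan-1-ium tetrafluoroborate | C[C@@H]1CC[C@@H](C)[S+]1Cc1ccc(OCOC)cc1.F[B-](F)(F)F | intermediate
16 | (6E)-4-bromo-6-[3,5-bis(methoxymethoxy)benzylidene]-3-(methoxymethoxy)cyclohexa-2,4-dien-1-one | O=C1C=C(OCOC)C(Br)=C/C1=C\c1cc(OCOC)cc(OCOC)c1 | intermediate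
17 | (2R,5R)-2,5-dimethylthiolan-1-ium-1-yl [4-(methoxymethoxy)phenyl]methanide | C[C@@H]1CC[C@@H](C)[S+]1[CH-]c1ccc(OCOC)cc1 | intermediate
18 | 4-bromo-2-{(1R,2S)-1-[3,5-bis(methoxymethoxy)phenyl]-2-[(2R,5R)-2,5-dimethylthiolan-1-ium-1-yl]-2-[4-(methoxymethoxy)phenyl]ethyl}-5-(methoxymethoxy)phenolate | [O-]c1cc(OCOC)c(Br)cc1[C@@H](c1cc(OCOC)cc(OCOC)c1)[C@@H](c1ccc(OCOC)cc1)[S+]1[C@H](C)CC[C@H]1C | intermediate
19 | (2R,3R)-5-bromo-3-[3,5-bis(methoxymethoxy)phenyl]-6-(methoxymethoxy)-2-[4-(methoxymethoxy)phenyl]-2,3-dihydro-1-benzofuran | Brc1cc2c(cc1OCOC)O[C@@H](c1ccc(OCOC)cc1)[C@@H]2c1cc(OCOC)cc(OCOC)c1 | intermediate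
20 | [(2R,3R)-3-[3,5-bis(methoxymethoxy)phenyl]-6-(methoxymethoxy)-2-[4-(methoxymethoxy)phenyl]-2,3-dihydro-1-benzofuran-5-yl]lithium | [Li]c1cc2c(cc1OCOC)O[C@@H](c1ccc(OCOC)cc1)[C@@H]2c1cc(OCOC)cc(OCOC)c1 | intermediate
21 | lithium [(2R,3R)-3-[3,5-bis(methoxymethoxy)phenyl]-6-(methoxymethoxy)-2-[4-(methoxymethoxy)phenyl]-2,3-dihydro-1-benzofuran-5-yl]tri(propan-2-yloxy)borate | CC(C)O[B-](OC(C)C)(OC(C)C)c1cc2c(cc1OCOC)O[C@@H](c1ccc(OCOC)cc1)[C@@H]2c1cc(OCOC)cc(OCOC)c1.[Li+] | intermediate
22 | [(2R,3R)-3-[3,5-bis(methoxymethoxy)phenyl]-6-(methoxymethoxy)-2-[4-(methoxymethoxy)phenyl]-2,3-dihydro-1-benzofuran-5-yl]boronic acid | OB(O)c1cc2c(cc1OCOC)O[C@@H](c1ccc(OCOC)cc1)[C@@H]2c1cc(OCOC)cc(OCOC)c1 | intermediate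
23 | 5,7-dihydroxy-4H-chromen-4-one | O=c1ccoc2cc(O)cc(O)c12 | starting material
24 | 3-chloro-3-methylbut-1-yne | C#CC(C)(C)Cl | starting material
25 | 5-hydroxy-7-[(2-methylbut-3-yn-2-yl)oxy]-4H-chromen-4-one | O=c1ccoc2cc(OC(C)(C)C#C)cc(O)c12 | intermediate
26 | 5-(methoxymethoxy)-7-[(2-methylbut-3-yn-2-yl)oxy]-4H-chromen-4-one | O=c1ccoc2cc(OC(C)(C)C#C)cc(OCOC)c12 | intermediate
27 | 7-hydroxy-5-(methoxymethoxy)-8-(3-methylbuta-1,2-dien-1-yl)-4H-chromen-4-one | O=c1ccoc2c(C=C=C(C)C)c(O)cc(OCOC)c12 | intermediate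
28 | 5-(methoxymethoxy)-8,8-dimethyl-4H,8H-pyrano[2,3-h]chromen-4-one | O=c1ccoc2c3C=CC(C)(C)Oc3cc(OCOC)c12 | intermediate
29 | (2S)-2-{(2R,3R)-3-[3,5-bis(methoxymethoxy)phenyl]-6-(methoxymethoxy)-2-[4-(methoxymethoxy)phenyl]-2,3-dihydro-1-benzofuran-5-yl}-5-(methoxymethoxy)-8,8-dimethyl-2,3-dihydro-4H,8H-pyrano[2,3-h]chromen-4-one | CC1(C)C=Cc2c(O1)cc(OCOC)c1c2O[C@H](c2cc3c(cc2OCOC)O[C@@H](c2ccc(OCOC)cc2)[C@@H]3c2cc(OCOC)cc(OCOC)c2)CC1=O | intermediate
30 | (2S)-2-[(2R,3R)-3-(3,5-dihydroxyphenyl)-6-hydroxy-2-(4-hydroxyphenyl)-2,3-dihydro-1-benzofuran-5-yl]-5-hydroxy-8,8-dimethyl-2,3-dihydro-4H,8H-pyrano[2,3-h]chromen-4-one | CC1(C)C=Cc2c(O1)cc(O)c1c2O[C@H](c2cc3c(cc2O)O[C@@H](c2ccc(O)cc2)[C@@H]3c2cc(O)cc(O)c2)CC1=O | intermediate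
31 | (2S,8Z)-2-[(2R,3R)-3-(3,5-dihydroxyphenyl)-6-hydroxy-2-(4-hydroxyphenyl)-2,3-dihydro-1-benzofuran-5-yl]-5-hydroxy-8-(3-methylbut-2-en-1-ylidene)-2,3-dihydro-4H-chromene-4,7(8H)-dione | CC(C)=C/C=C1\C(=O)C=C(O)C2=C1O[C@H](c1cc3c(cc1O)O[C@@H](c1ccc(O)cc1)[C@@H]3c1cc(O)cc(O)c1)CC2=O | intermediate
32 | (2S)-2-[(2R,3R)-3-(3,5-dihydroxyphenyl)-6-hydroxy-2-(4-hydroxyphenyl)-2,3-dihydro-1-benzofuran-5-yl]-5,7-dihydroxy-8-[(1Z)-3-methylbuta-1,3-dien-1-yl]-2,3-dihydro-4H-chromen-4-one (CNP0284772.1) | C=C(C)/C=C\c1c(O)cc(O)c2c1O[C@H](c1cc3c(cc1O)O[C@@H](c1ccc(O)cc1)[C@@H]3c1cc(O)cc(O)c1)CC2=O | target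

**Step count**

Total: 17 steps. Longest linear sequence: 8 steps (1, 3, 4, 10, 11, 15, 16, 17).

**Three steps most likely to fail**

Step 17 (photochemical chromene opening). The product dienylphenol also absorbs and can re-close to the chromene, so the reaction may stall at a photostationary mixture. The diene may isomerise E/Z, and light may reversibly open the flavanone ring and erode C2. The fallback builds the Z-diene from an alkyne; it sets out from 22 and 23 and returns at 32. Chromone 23 would be bis-protected (NaH, MOMCl, DMF) to 5,7-bis(methoxymethoxy)-4H-chromen-4-one F1 and iodinated at C8 (N-iodosuccinimide, DMF) to 8-iodo-5,7-bis(methoxymethoxy)-4H-chromen-4-one F2. Rhodium-catalysed addition of 22 under the conditions of step 15 would give the (2S)-8-iodoflavanone F3. Sonogashira coupling with 2-methylbut-1-en-3-yne (Pd(PPh3)2Cl2, CuI, Et3N, sealed tube) would give the hexa-MOM 8-(3-methylbut-3-en-1-yn-1-yl)flavanone F4. The MOM groups would be removed at this stage (aq HCl, MeOH–THF), because the dienylphenol would cyclise to the chromene in acid, giving the hexahydroxy enyne F5. Z-selective semireduction of the conjugated enyne (zinc dust activated with Cu(OAc)2 and AgNO3, MeOH–H2O, rt) would then give 32.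

Step 15 (rhodium-catalysed arylation). Transmetalation and insertion of the hindered, electron-rich ortho-alkoxy aryl group may be slower than protodeboronation, and catalyst control of the new centre may be incomplete. The fallback goes through a chalcone; it sets out from 19 and 28 and returns at 29. Bromide 19 would be formylated (n-BuLi, THF, −78 °C; DMF) to (2R,3R)-3-[3,5-bis(methoxymethoxy)phenyl]-6-(methoxymethoxy)-2-[4-(methoxymethoxy)phenyl]-2,3-dihydro-1-benzofuran-5-carbaldehyde F6. Chromone 28 would be opened with hot aqueous-ethanolic NaOH (loss of formate) to 1-[5-hydroxy-7-(methoxymethoxy)-2,2-dimethyl-2H-chromen-6-yl]ethan-1-one F7, which has only one free phenol, the one next to the pyran carbon. Claisen–Schmidt condensation of F6 and F7 (KOH, EtOH) would give the (E)-2'-hydroxychalcone F8. Oxa-Michael ring closure (NaOAc, EtOH, reflux) would give 29 together with its C2 epimer, the (2R)-flavanone F9; the two are diastereomers and would be separated by chromatography.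

Step 10 (key annulation). Shielding of the ylide face may be incomplete, the betaine may close before it equilibrates (cis product), and the phenoxide or sulfinate may instead be benzylated by the electron-rich sulfonium salt. The fallback moves stereocontrol to a separation; it sets out from 8 and 14 and returns at 19. Bromide 14, tetrahydrothiophene and AgBF4 would give the achiral, less hindered salt 1-[4-(methoxymethoxy)benzyl]thiolan-1-ium tetrafluoroborate F10. Annulation of 8 with F10 (Cs2CO3, MeCN) would give the racemic trans product, that is 19 together with its (2S,3S) enantiomer F11. Preparative HPLC on a chiral stationary phase would deliver 19.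

**Further compounds**

F1 | step 17 | 5,7-bis(methoxymethoxy)-4H-chromen-4-one | O=c1ccoc2cc(OCOC)cc(OCOC)c12
F2 | step 17 | 8-iodo-5,7-bis(methoxymethoxy)-4H-chromen-4-one | O=c1ccoc2c(I)c(OCOC)cc(OCOC)c12
F3 | step 17 | (2S)-2-{(2R,3R)-3-[3,5-bis(methoxymethoxy)phenyl]-6-(methoxymethoxy)-2-[4-(methoxymethoxy)phenyl]-2,3-dihydro-1-benzofuran-5-yl}-8-iodo-5,7-bis(methoxymethoxy)-2,3-dihydro-4H-chromen-4-one | COCOc1cc(OCOC)c2c(c1I)O[C@H](c1cc3c(cc1OCOC)O[C@@H](c1ccc(OCOC)cc1)[C@@H]3c1cc(OCOC)cc(OCOC)c1)CC2=O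
F4 | step 17 | (2S)-2-{(2R,3R)-3-[3,5-bis(methoxymethoxy)phenyl]-6-(methoxymethoxy)-2-[4-(methoxymethoxy)phenyl]-2,3-dihydro-1-benzofuran-5-yl}-5,7-bis(methoxymethoxy)-8-(3-methylbut-3-en-1-yn-1-yl)-2,3-dihydro-4H-chromen-4-one | COCOc1cc(OCOC)c2c(c1C#CC(C)=C)O[C@H](c1cc3c(cc1OCOC)O[C@@H](c1ccc(OCOC)cc1)[C@@H]3c1cc(OCOC)cc(OCOC)c1)CC2=O
F5 | step 17 | (2S)-2-[(2R,3R)-3-(3,5-dihydroxyphenyl)-6-hydroxy-2-(4-hydroxyphenyl)-2,3-dihydro-1-benzofuran-5-yl]-5,7-dihydroxy-8-(3-methylbut-3-en-1-yn-1-yl)-2,3-dihydro-4H-chromen-4-one | Oc1cc(O)c2c(c1C#CC(C)=C)O[C@H](c1cc3c(cc1O)O[C@@H](c1ccc(O)cc1)[C@@H]3c1cc(O)cc(O)c1)CC2=O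
F6 | step 15 | (2R,3R)-3-[3,5-bis(methoxymethoxy)phenyl]-6-(methoxymethoxy)-2-[4-(methoxymethoxy)phenyl]-2,3-dihydro-1-benzofuran-5-carbaldehyde | O=Cc1cc2c(cc1OCOC)O[C@@H](c1ccc(OCOC)cc1)[C@@H]2c1cc(OCOC)cc(OCOC)c1
F7 | step 15 | 1-[5-hydroxy-7-(methoxymethoxy)-2,2-dimethyl-2H-chromen-6-yl]ethan-1-one | CC(=O)c1c(O)c2C=CC(C)(C)Oc2cc1OCOC
F8 | step 15 | (2E)-3-{(2R,3R)-3-[3,5-bis(methoxymethoxy)phenyl]-6-(methoxymethoxy)-2-[4-(methoxymethoxy)phenyl]-2,3-dihydro-1-benzofuran-5-yl}-1-[5-hydroxy-7-(methoxymethoxy)-2,2-dimethyl-2H-chromen-6-yl]prop-2-en-1-one | O=C(/C=C/c1cc2c(cc1OCOC)O[C@@H](c1ccc(OCOC)cc1)[C@@H]2c1cc(OCOC)cc(OCOC)c1)c1c(O)c2C=CC(C)(C)Oc2cc1OCOC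
F9 | step 15 | (2R)-2-{(2R,3R)-3-[3,5-bis(methoxymethoxy)phenyl]-6-(methoxymethoxy)-2-[4-(methoxymethoxy)phenyl]-2,3-dihydro-1-benzofuran-5-yl}-5-(methoxymethoxy)-8,8-dimethyl-2,3-dihydro-4H,8H-pyrano[2,3-h]chromen-4-one | CC1(C)C=Cc2c(O1)cc(OCOC)c1c2O[C@@H](c2cc3c(cc2OCOC)O[C@@H](c2ccc(OCOC)cc2)[C@@H]3c2cc(OCOC)cc(OCOC)c2)CC1=O
F10 | step 10 | 1-[4-(methoxymethoxy)benzyl]thiolan-1-ium tetrafluoroborate | COCOc1ccc(C[S+]2CCCC2)cc1.F[B-](F)(F)F
F11 | step 10 | (2S,3S)-5-bromo-3-[3,5-bis(methoxymethoxy)phenyl]-6-(methoxymethoxy)-2-[4-(methoxymethoxy)phenyl]-2,3-dihydro-1-benzofuran | Brc1cc2c(cc1OCOC)O[C@H](c1ccc(OCOC)cc1)[C@H]2c1cc(OCOC)cc(OCOC)c1
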